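**Plan**
- Cuts: after the three benzyl ethers and the tert-butyl ester are removed, the retrosynthesis cuts O1–C8a (ring C). It then cuts C2–C3 of the open 1,3-diketone, then C4a–C4 and C5–C1' on ring A, and the aryl–carboxyl bond on ring B.
- Enabling feature: O1 sits on C8a of ring A, ortho to C4a, which carries the C4 carbonyl. A fluorine on C8a is therefore an activated leaving group for the enolate oxygen on C2, and the other ortho carbon, C5, is blocked by heptyl.
- Ring A, forward: 3-bromo-5-fluorophenol is benzylated, heptylated, brominated para to oxygen and acetylated.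
- Ring B, forward: methyl (3,5-dihydroxyphenyl)acetate is benzylated, formylated, oxidised and tert-butylated, and its side chain is turned into an acyl donor.
- Rings A and B are bought as arenes. A Claisen condensation joins them, ring C (the only ring made) closes next, and acidolysis plus hydrogenolysis finish the synthesis.
- Stereochemistry: the target has no stereocentre and no stereogenic double bond, so nothing has to be controlled.

Key step: step 12

Remark: chromone numbering (O1, C2, C3, C4, C4a, C5–C8, C8a) is used for rings A and C in the open-chain precursors as well. The 1,3-diketone is drawn in its diketo form, although it should be largely enolised.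

**Step 1**
Reactants: 1 3-bromo-5-fluorophenol
Product: 2 1-(benzyloxy)-3-bromo-5-fluorobenzene
Conditions: BnBr, K2CO3, DMF, rt
Reagents that add atoms: benzyl bromide, BrCc1ccccc1
Why: Williamson ether synthesis on an acidic halophenol; neither aryl halide is activated towards substitution under these mild conditions.

**Step 2**
Reactants: 2 1-(benzyloxy)-3-bromo-5-fluorobenzene, 3 heptylmagnesium bromide
Product: 4 1-(benzyloxy)-3-fluoro-5-heptylbenzene
Conditions: PdCl2(dppf) (3 mol %), THF, 0 → 40 °C
Reagents that add atoms: none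
Why: Kumada–Corriu coupling, in which zerovalent palladium inserts only into C–Br (C–F and the benzyl ether are left alone) and the wide bite angle of dppf makes reductive elimination faster than β-hydride elimination from the primary alkyl group.

**Step 3**
Reactants: 4 1-(benzyloxy)-3-fluoro-5-heptylbenzene
Product: 5 5-(benzyloxy)-2-bromo-1-fluoro-3-heptylbenzene
Conditions: NBS (1.0 equiv), MeCN, 0 °C → rt, dark
Reagents that add atoms: N-bromosuccinimide, O=C1CCC(=O)N1Br
Why: Electrophilic aromatic bromination; NBS in acetonitrile is known to attack aryl ethers para to oxygen even in 3,5-disubstituted cases, the small fluorine keeps that site accessible, and polar conditions in the dark suppress radical bromination of the benzylic positions.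

**Step 4**
Reactants: 5 5-(benzyloxy)-2-bromo-1-fluoro-3-heptylbenzene
Product: 7 1-[4-(benzyloxy)-2-fluoro-6-heptylphenyl]ethan-1-one, via aryllithium 6 (not isolated)
Conditions: n-BuLi, THF, −78 °C; MeC(O)N(OMe)Me, −78 → 0 °C; then 1 M HCl
Reagents that add atoms: N-methoxy-N-methylacetamide, CC(=O)N(C)OC
Why: Bromine–lithium exchange is faster than benzylic deprotonation at −78 °C, where an ortho-fluoroaryllithium does not yet lose LiF, and the Weinreb ketone synthesis adds the aryl group only once.

**Step 5**
Reactants: 8 methyl 2-(3,5-dihydroxyphenyl)acetate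
Product: 9 methyl 2-[3,5-bis(benzyloxy)phenyl]acetate
Conditions: BnBr (2.2 equiv), K2CO3, acetone, reflux
Reagents that add atoms: benzyl bromide, BrCc1ccccc1
Why: Double Williamson ether synthesis; carbonate is too weak to deprotonate the arylacetate α-carbon or to touch the methyl ester.

**Step 6**
Reactants: 9 methyl 2-[3,5-bis(benzyloxy)phenyl]acetate
Product: 11 methyl 2-[3,5-bis(benzyloxy)-2-formylphenyl]acetate, via aryl iminium chloride 10 (not isolated)
Conditions: POCl3, DMF, 0 → 60 °C; then H2O, rt
Reagents that add atoms: N,N-dimethylformamide, CN(C)C=O; water, O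
Why: Vilsmeier–Haack formylation, which on 3,5-dialkoxyphenylacetates is known to go to C2 (ortho to one ether and para to the other) rather than to the more crowded C4 between the two ethers.

**Step 7**
Reactants: 11 methyl 2-[3,5-bis(benzyloxy)-2-formylphenyl]acetate
Product: 12 2,4-bis(benzyloxy)-6-(2-methoxy-2-oxoethyl)benzoic acid
Conditions: NaClO2, NaH2PO4, 2-methyl-2-butene, t-BuOH–THF–H2O, 0 °C → rt
Reagents that add atoms: sodium chlorite, [Na+].[O-]Cl=O
Why: Pinnick oxidation turns the aldehyde into the acid under buffered conditions, and the alkene takes up the hypochlorous acid that would otherwise chlorinate the electron-rich ring.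

**Step 8**
Reactants: 12 2,4-bis(benzyloxy)-6-(2-methoxy-2-oxoethyl)benzoic acid
Product: 13 tert-butyl 2,4-bis(benzyloxy)-6-(2-methoxy-2-oxoethyl)benzoate
Conditions: Cl3CC(=NH)Ot-Bu, BF3·OEt2 (cat.), CH2Cl2–cyclohexane, 0 °C → rt
Reagents that add atoms: tert-butyl 2,2,2-trichloroacetimidate, CC(C)(C)OC(=N)C(Cl)(Cl)Cl
Why: Trichloroacetimidate esterification makes the new bond at the carboxyl oxygen and not at the acyl carbon, so the two ortho substituents do not slow it.

**Step 9**
Reactants: 13 tert-butyl 2,4-bis(benzyloxy)-6-(2-methoxy-2-oxoethyl)benzoate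
Product: 14 2-[3,5-bis(benzyloxy)-2-(tert-butoxycarbonyl)phenyl]acetic acid
Conditions: LiOH, THF–H2O, 0 °C → rt; then cold 1 M HCl to pH 3–4
Reagents that add atoms: lithium hydroxide, [Li+].[OH-]
Why: Saponification (BAc2) cleaves the unhindered aliphatic methyl ester, while the di-ortho-substituted tert-butyl benzoate is inert to hydroxide.

**Step 10**
Reactants: 14 2-[3,5-bis(benzyloxy)-2-(tert-butoxycarbonyl)phenyl]acetic acid
Product: 15 tert-butyl 2,4-bis(benzyloxy)-6-[2-(1H-benzotriazol-1-yl)-2-oxoethyl]benzoate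
Conditions: 1H-benzotriazole, N,N'-dicyclohexylcarbodiimide, CH2Cl2, 0 °C → rt
Reagents that add atoms: 1H-benzotriazole, c1ccc2[nH]nnc2c1
Why: Carbodiimide coupling gives an isolable N-acylbenzotriazole under neutral conditions, so no acid is released that could attack the tert-butyl ester.

**Step 11**
Reactants: 7 1-[4-(benzyloxy)-2-fluoro-6-heptylphenyl]ethan-1-one, 15 tert-butyl 2,4-bis(benzyloxy)-6-[2-(1H-benzotriazol-1-yl)-2-oxoethyl]benzoate
Product: 16 tert-butyl 2,4-bis(benzyloxy)-6-{4-[4-(benzyloxy)-2-fluoro-6-heptylphenyl]-2,4-dioxobutyl}benzoate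
Conditions: MgBr2·OEt2 (2.5 equiv), i-Pr2NEt (3 equiv), CH2Cl2, rt
Reagents that add atoms: none
Why: Crossed Claisen condensation under soft enolisation: coordination to MgBr2 acidifies the methyl ketone enough for the amine to enolise it, N-acylbenzotriazoles are established C-acylating partners under these conditions, and magnesium chelation of the diketone formed prevents a second acylation.

**Step 12**
Reactants: 16 tert-butyl 2,4-bis(benzyloxy)-6-{4-[4-(benzyloxy)-2-fluoro-6-heptylphenyl]-2,4-dioxobutyl}benzoate
Product: 18 tert-butyl 2,4-bis(benzyloxy)-6-{[7-(benzyloxy)-5-heptyl-4-oxo-4H-chromen-2-yl]methyl}benzoate, via potassium enolate 17 (not isolated)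
Conditions: K2CO3 (2 equiv), DMF, 90 °C, Ar
Reagents that add atoms: none
Why: K2CO3 removes a proton from C3, and in the U-shaped (Z)-enolate 17 the oxygen on C2 lies next to the fluorine-bearing C8a, adds to it and gives a Meisenheimer anion whose charge sits on C4a, C6 and C8 and drains into the C4 carbonyl before fluoride departs. The closest known reaction type is the base-mediated cyclisation of 1-(2-fluoroaryl)-1,3-diketones to chromones, the oxygen analogue of the cycloaracylation used for 4-quinolones. Ring C closes as a six-membered ring by intramolecular addition–elimination (SNAr) at an aromatic carbon, forming O1–C8a, and no stereocentre arises. Site selectivity is fixed by the substrate, since only one ortho carbon bears a leaving group, and the benzyloxy (C7) and heptyl (C5) donors stand meta to C8a, away from the carbons that take up the charge. Oxygen rather than carbon arylates because C3 could only close a four-membered ring and the benzylic CH2 would have to be deprotonated a second time, which carbonate cannot do. Acyl transfer to the enolate from the ring B carboxyl (through oxygen to an isocoumarin, through C3 to a naphthalenediol) is held off by the tert-butyl ester wedged between two ortho substituents, and argon protects the acidic C2–CH2 of the product from autoxidation.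

**Step 13**
Reactants: 18 tert-butyl 2,4-bis(benzyloxy)-6-{[7-(benzyloxy)-5-heptyl-4-oxo-4H-chromen-2-yl]methyl}benzoate
Product: 19 2,4-bis(benzyloxy)-6-{[7-(benzyloxy)-5-heptyl-4-oxo-4H-chromen-2-yl]methyl}benzoic acid
Conditions: CF3CO2H–CH2Cl2 (1:4), 0 °C → rt
Reagents that add atoms: none
Why: Acidolysis of the tert-butyl ester (AAL1, loss of isobutene) is done while the phenols are still benzylated, because the protected acid resists protodecarboxylation far better than a free 2,4-dihydroxybenzoic acid would in acid.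

**Step 14**
Reactants: 19 2,4-bis(benzyloxy)-6-{[7-(benzyloxy)-5-heptyl-4-oxo-4H-chromen-2-yl]methyl}benzoic acid
Product: 20 siphulin, 2-[(5-heptyl-7-hydroxy-4-oxo-4H-chromen-2-yl)methyl]-4,6-dihydroxybenzoic acid
Conditions: H2 (1 atm), 10% Pd/C, EtOAc–MeOH, rt
Reagents that add atoms: none
Why: Catalytic hydrogenolysis removes the three aryl benzyl ethers at room temperature and neutral pH, conditions under which the vinylogous-ester C2=C3 bond of chromones normally persists and the labile hydroxybenzoic acid is spared heat and acid.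

**Compound list**
1 | 3-bromo-5-fluorophenol | Oc1cc(F)cc(Br)c1 | starting material
2 | 1-(benzyloxy)-3-bromo-5-fluorobenzene | Fc1cc(Br)cc(OCc2ccccc2)c1 | intermediate
3 | heptylmagnesium bromide | CCCCCCC[Mg]Br | starting material
4 | 1-(benzyloxy)-3-fluoro-5-heptylbenzene | CCCCCCCc1cc(F)cc(OCc2ccccc2)c1 | intermediate
5 | 5-(benzyloxy)-2-bromo-1-fluoro-3-heptylbenzene | CCCCCCCc1cc(OCc2ccccc2)cc(F)c1Br | intermediate
6 | [4-(benzyloxy)-2-fluoro-6-heptylphenyl]lithium | CCCCCCCc1cc(OCc2ccccc2)cc(F)c1[Li] | intermediate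
7 | 1-[4-(benzyloxy)-2-fluoro-6-heptylphenyl]ethan-1-one | CCCCCCCc1cc(OCc2ccccc2)cc(F)c1C(C)=O | intermediate
8 | methyl 2-(3,5-dihydroxyphenyl)acetate | COC(=O)Cc1cc(O)cc(O)c1 | starting material
9 | methyl 2-[3,5-bis(benzyloxy)phenyl]acetate | COC(=O)Cc1cc(OCc2ccccc2)cc(OCc2ccccc2)c1 | intermediate
10 | {[2,4-bis(benzyloxy)-6-(2-methoxy-2-oxoethyl)phenyl]methylidene}dimethylammonium chloride | COC(=O)Cc1cc(OCc2ccccc2)cc(OCc2ccccc2)c1C=[N+](C)C.[Cl-] | intermediate
11 | methyl 2-[3,5-bis(benzyloxy)-2-formylphenyl]acetate | COC(=O)Cc1cc(OCc2ccccc2)cc(OCc2ccccc2)c1C=O | intermediate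
12 | 2,4-bis(benzyloxy)-6-(2-methoxy-2-oxoethyl)benzoic acid | COC(=O)Cc1cc(OCc2ccccc2)cc(OCc2ccccc2)c1C(=O)O | intermediate
13 | tert-butyl 2,4-bis(benzyloxy)-6-(2-methoxy-2-oxoethyl)benzoate | COC(=O)Cc1cc(OCc2ccccc2)cc(OCc2ccccc2)c1C(=O)OC(C)(C)C | intermediate
14 | 2-[3,5-bis(benzyloxy)-2-(tert-butoxycarbonyl)phenyl]acetic acid | OC(=O)Cc1cc(OCc2ccccc2)cc(OCc2ccccc2)c1C(=O)OC(C)(C)C | intermediate
15 | tert-butyl 2,4-bis(benzyloxy)-6-[2-(1H-benzotriazol-1-yl)-2-oxoethyl]benzoate | O=C(Cc1cc(OCc2ccccc2)cc(OCc2ccccc2)c1C(=O)OC(C)(C)C)n1nnc2ccccc12 | intermediate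
16 | tert-butyl 2,4-bis(benzyloxy)-6-{4-[4-(benzyloxy)-2-fluoro-6-heptylphenyl]-2,4-dioxobutyl}benzoate | CCCCCCCc1cc(OCc2ccccc2)cc(F)c1C(=O)CC(=O)Cc1cc(OCc2ccccc2)cc(OCc2ccccc2)c1C(=O)OC(C)(C)C | intermediate
17 | potassium (Z)-enolate of 16, charge drawn on the oxygen at C2, cis to the aroyl group | CCCCCCCc1cc(OCc2ccccc2)cc(F)c1C(=O)/C=C(\[O-])Cc1cc(OCc2ccccc2)cc(OCc2ccccc2)c1C(=O)OC(C)(C)C.[K+] | intermediate
18 | tert-butyl 2,4-bis(benzyloxy)-6-{[7-(benzyloxy)-5-heptyl-4-oxo-4H-chromen-2-yl]methyl}benzoate | CCCCCCCc1cc(OCc2ccccc2)cc2oc(Cc3cc(OCc4ccccc4)cc(OCc4ccccc4)c3C(=O)OC(C)(C)C)cc(=O)c12 | intermediate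
19 | 2,4-bis(benzyloxy)-6-{[7-(benzyloxy)-5-heptyl-4-oxo-4H-chromen-2-yl]methyl}benzoic acid | CCCCCCCc1cc(OCc2ccccc2)cc2oc(Cc3cc(OCc4ccccc4)cc(OCc4ccccc4)c3C(=O)O)cc(=O)c12 | intermediate
20 | siphulin, 2-[(5-heptyl-7-hydroxy-4-oxo-4H-chromen-2-yl)methyl]-4,6-dihydroxybenzoic acid | CCCCCCCc1cc(O)cc2oc(Cc3cc(O)cc(O)c3C(=O)O)cc(=O)c12 | target

**Step count**
- Total: 14 steps.
- Longest linear sequence: 10 steps (steps 5–14, from 8).
- The ring A branch runs over 8 steps (steps 1–4 and 11–14).

**Steps most likely to fail**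

**Step 11.**
- Risk: the α-CH2 of acyl donor 15 is benzylic and may be enolised faster than the hindered methyl ketone. Ketene formation and self-condensation of the donor, or O-acylation, could then outrun the wanted C-acylation.
- Fallback: aldol addition and oxidation replace the acylation. It sets out from 13 and 7 and comes back at 16.
- i-Bu2AlH (1 equiv, CH2Cl2, −78 °C) should reduce only the unhindered methyl ester of 13, giving the aldehyde tert-butyl 2,4-bis(benzyloxy)-6-(2-oxoethyl)benzoate F1.
- Ketone 7 is converted with LiN(i-Pr)2 (THF, −78 °C) into lithium 1-[4-(benzyloxy)-2-fluoro-6-heptylphenyl]ethen-1-olate F2. This adds to F1 and is quenched cold, before the aldolate can lactonise onto the ester.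
- The product is the racemic aldol tert-butyl 2,4-bis(benzyloxy)-6-{4-[4-(benzyloxy)-2-fluoro-6-heptylphenyl]-2-hydroxy-4-oxobutyl}benzoate F3.
- Dess–Martin periodinane (CH2Cl2, rt) then oxidises the carbinol, erases the stereocentre and delivers 16.

**Step 12.**
- Risk: the two ortho substituents twist the C4 carbonyl out of the plane of ring A, and the para benzyloxy group feeds electron density into it, so the addition to C8a may be slow. Prolonged heating would then open the way to retro-Claisen cleavage and to attack on the ring B ester.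
- Fallback: the same O1–C8a closure is run on a more electron-poor ring A, with heptyl put on afterwards. It sets out from 2 and comes back at 18.
- LiN(i-Pr)2 (THF, −78 °C) should remove the most acidic ring proton of 2, the one flanked by fluorine and bromine, to give [4-(benzyloxy)-2-bromo-6-fluorophenyl]lithium F4.
- N-methoxy-N-methylacetamide traps it at −78 °C as 1-[4-(benzyloxy)-2-bromo-6-fluorophenyl]ethan-1-one F5.
- Condensation with 15 under the conditions of step 11 gives tert-butyl 2,4-bis(benzyloxy)-6-{4-[4-(benzyloxy)-2-bromo-6-fluorophenyl]-2,4-dioxobutyl}benzoate F6. Its bromine stands meta to the C–F carbon and stabilises the anionic adduct inductively.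
- K2CO3 in DMF should then displace fluoride, by far the better leaving group in SNAr, to give tert-butyl 2,4-bis(benzyloxy)-6-{[7-(benzyloxy)-5-bromo-4-oxo-4H-chromen-2-yl]methyl}benzoate F7.
- Heptylzinc bromide F8, made from 3 and ZnBr2 in THF, is finally joined to C5 by Negishi coupling (PdCl2(dppf), THF, 50 °C) to give 18.

**Step 4.**
- Risk: the hindered aryllithium may act as a base towards the α-protons of the acetamide and simply be protonated. It can also lose LiF to an aryne if the temperature drifts upwards.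
- Fallback: cross-coupling with a masked acetyl group replaces the organolithium acylation. It sets out from 5 and comes back at 7.
- Stille coupling of 5 with tributyl(1-ethoxyvinyl)stannane (Pd(PPh3)4, toluene, 100 °C) should give the enol ether 5-(benzyloxy)-2-(1-ethoxyethenyl)-1-fluoro-3-heptylbenzene F9.
- 1 M HCl in THF at rt hydrolyses F9 to 7.

**Further compounds**
F1 | step 11 | tert-butyl 2,4-bis(benzyloxy)-6-(2-oxoethyl)benzoate | O=CCc1cc(OCc2ccccc2)cc(OCc2ccccc2)c1C(=O)OC(C)(C)C
F2 | step 11 | lithium 1-[4-(benzyloxy)-2-fluoro-6-heptylphenyl]ethen-1-olate | CCCCCCCc1cc(OCc2ccccc2)cc(F)c1C(=C)[O-].[Li+]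
F3 | step 11 | tert-butyl 2,4-bis(benzyloxy)-6-{4-[4-(benzyloxy)-2-fluoro-6-heptylphenyl]-2-hydroxy-4-oxobutyl}benzoate (racemic) | CCCCCCCc1cc(OCc2ccccc2)cc(F)c1C(=O)CC(O)Cc1cc(OCc2ccccc2)cc(OCc2ccccc2)c1C(=O)OC(C)(C)C
F4 | step 12 | [4-(benzyloxy)-2-bromo-6-fluorophenyl]lithium | [Li]c1c(F)cc(OCc2ccccc2)cc1Br
F5 | step 12 | 1-[4-(benzyloxy)-2-bromo-6-fluorophenyl]ethan-1-one | CC(=O)c1c(F)cc(OCc2ccccc2)cc1Br
F6 | step 12 | tert-butyl 2,4-bis(benzyloxy)-6-{4-[4-(benzyloxy)-2-bromo-6-fluorophenyl]-2,4-dioxobutyl}benzoate | O=C(CC(=O)Cc1cc(OCc2ccccc2)cc(OCc2ccccc2)c1C(=O)OC(C)(C)C)c1c(F)cc(OCc2ccccc2)cc1Br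
F7 | step 12 | tert-butyl 2,4-bis(benzyloxy)-6-{[7-(benzyloxy)-5-bromo-4-oxo-4H-chromen-2-yl]methyl}benzoate | Brc1cc(OCc2ccccc2)cc2oc(Cc3cc(OCc4ccccc4)cc(OCc4ccccc4)c3C(=O)OC(C)(C)C)cc(=O)c12
F8 | step 12 | heptylzinc bromide | CCCCCCC[Zn]Br
F9 | step 4 | 5-(benzyloxy)-2-(1-ethoxyethenyl)-1-fluoro-3-heptylbenzene | CCCCCCCc1cc(OCc2ccccc2)cc(F)c1C(=C)OCC
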